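The numbers of this flask belong to no real substance; what happens was integrated by code.

Every flask held 1.0 M of substrate against 2.00 M of second nucleophile, twice as much, and the flasks differed in temperature.

common to all: substrate 1.0 M; first nucleophile 0.900 M; second nucleophile 2.00 M; capture agent 0.0500 M; time 20 h

| run | temperature |
|---|---|
| Thursday's | 5 °C |
| Monday's | 45 °C |
| Wednesday's | 25 °C |

* which flask leads in amount of target, in percent of the substrate charged ("all alike" within 1.5 percentage points) (Thursday's / Monday's / Wednesday's / all alike)
* how much target is there at the end, in percent of the substrate charged: Thursday's
* how much target is there at the end, in percent of the substrate charged: Monday's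
* how much target is there at the end, in percent of the substrate charged: Wednesday's

- the list of constants is for 25 °C, to be carried to other temperatures by the activation energies

    substrate → open intermediate (k1 = 0.198 min⁻¹, Ea1 = 76.0 kJ mol⁻¹)
    first nucleophile + open intermediate → target (k2 = 2.44 M⁻¹ min⁻¹, Ea2 = 70.0 kJ mol⁻¹)
    second nucleophile + open intermediate → other capture product (k3 = 0.689 M⁻¹ min⁻¹, Ea3 = 71.0 kJ mol⁻¹)
    open intermediate → solvolysis product (k4 = 1.35 min⁻¹, Ea4 = 87.0 kJ mol⁻¹)
    second nucleophile + target → over-reaction product (k5 = 0.00211 M⁻¹ min⁻¹, Ea5 = 77.0 kJ mol⁻¹)
    open intermediate + capture agent → trapped intermediate (k6 = 0.0216 M⁻¹ min⁻¹, Ea6 = 63.0 kJ mol⁻¹)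
    second nucleophile → decomposition product (k7 = 1.63 × 10⁻⁵ min⁻¹, Ea7 = 104 kJ mol⁻¹)
    (constants at 25 °C)

The substrate opened to an open intermediate, which first nucleophile caught to give target, while second nucleophile and solvolysis competed for it. Second nucleophile then attacked the target itself. I began with Wednesday's, where the constants apply directly. There the substrate had a life of 5.05 min, and solvolysis by itself gave the open intermediate a life of 0.741 min. Both were far shorter than the run of 20 h, so in Wednesday's the target was made in the opening stretch of the run.

Two times remained: the run, and the life of target against second nucleophile. I treated that loss as pseudo-first-order, with c(second nucleophile) held at its charge, which gave a life of 3.95 h. Their ratio for Wednesday's was 5.06. This count of turnovers, the run time divided by the life of the target, was the quantity I carried, and with c(second nucleophile) held at its charge, e to its negative is the fraction of target surviving.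

The attack of second nucleophile on target speeds up 66-fold from Thursday's to Monday's. Spreading that factor evenly over the degrees gave 0.624 turnovers for Thursday's and 41.1 for Monday's. About half of the target would then survive in Thursday's, and hardly any in Monday's. For the target made I took Wednesday's starting share for all three flasks, 44.6%. My figures were 23.9% for Thursday's, 0.283% for Wednesday's and nothing measurable for Monday's. No step makes second nucleophile, so c(second nucleophile) falls during a run, and I expected these survivals to come out low.

The forecast named Thursday's and gave 29% for Thursday's, 0% for Monday's and 1.2% for Wednesday's, holding that “the excess second nucleophile then slowly consumes the target”.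

The flasks gave 29.0% in Thursday's, 0% in Monday's and 1.14% in Wednesday's, so Thursday's led.

In Wednesday's, c(second nucleophile) stood at 64.9% of its charge after 20.0 h, so the count is 5.06 turnovers on the charge and 3.28 on that final level, while 1.14% target beside 37.9% over-reaction product reads as 3.53 turnovers. Monday's recipe run at 20 °C counts 3.00 turnovers on the charge and 1.99 on its final 66.3% of second nucleophile, and its 4.74% target beside 35.5% over-reaction product reads as 2.14 turnovers.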